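**Plan**

1. Ring A is the hexasubstituted benzene, numbered C1 (benzylic CH2), C2 (OH), C3 (aroyl), C4 (OH), C5 (alkenyl), C6 (OMe); ring B is the 3-hydroxyphenyl ring.
2. Cuts: C3–C(=O) (aryllithium plus ring B aldehyde, then oxidation), C5–alkenyl (Suzuki–Miyaura), the isopropenyl group back to a lactol carbon (MeMgBr, oxidation, methylenation), and the bond from the ring A benzylic CH2 to the stereocentre.
3. Enabling feature: the CH2 on C1 is ortho to the C2 oxygen, so O=C2–C1=CH2 can be raised as an ortho-quinone methide. Its CH2 takes the enamine α-carbon of 5-methylhex-5-enal and the C2 oxygen closes a chroman-2-ol, the only ring formed (reopened later).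
4. Forward: iodine (C3) and bromine (C5) go onto the salicylaldehyde before any alkene exists; then sulfone, key step, lactol to isopropenyl, I/Li exchange and acylation at C3, Suzuki alkenylation at C5, removal of three MOM groups.
5. Stereochemistry: the single (R) centre is set in the key step by the (S)-diarylprolinol silyl ether and is carried through non-basic carbonyl chemistry; the (E)-alkene comes from syn-hydroboration and stereoretentive coupling.

Key step: step 8

Remark: the C4 oxygen is carried as a MOM ether from the start (from 2,4-dihydroxy-6-methoxybenzaldehyde), because a methyl ether there could later be cleaved only by a strong Lewis acid in the presence of three alkenes.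

**Route**

Step 1
Reactants: 1 2,4-dihydroxy-6-methoxybenzaldehyde
Product: 2 2-hydroxy-6-methoxy-4-(methoxymethoxy)benzaldehyde
Conditions: MOMCl (1.1 equiv), iPr2NEt, CH2Cl2, 0 °C
Reagents that add atoms: chloromethyl methyl ether, COCCl
Why: Williamson-type O-alkylation (acetal protection) should occur at the 4-hydroxyl, which is the more acidic one and is not held in the hydrogen bond to the formyl group, as is usual for 2,4-dihydroxy aryl carbonyl compounds.

Step 2
Reactants: 2 2-hydroxy-6-methoxy-4-(methoxymethoxy)benzaldehyde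
Product: 3 2-hydroxy-3-iodo-6-methoxy-4-(methoxymethoxy)benzaldehyde
Conditions: NIS (1.05 equiv), DMF, 0 °C to rt
Reagents that add atoms: N-iodosuccinimide, O=C1CCC(=O)N1I
Why: Electrophilic aromatic iodination should take place ortho to the free hydroxyl at C3 (flanked by OH and OMOM) rather than at the more crowded C5 between two ether groups, the pattern known for 2-hydroxy-4,6-dialkoxy aryl aldehydes and ketones.

Step 3
Reactants: 3 2-hydroxy-3-iodo-6-methoxy-4-(methoxymethoxy)benzaldehyde
Product: 4 3-bromo-6-hydroxy-5-iodo-2-methoxy-4-(methoxymethoxy)benzaldehyde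
Conditions: NBS (1.05 equiv), CH3CN, 0 °C to rt
Reagents that add atoms: N-bromosuccinimide, O=C1CCC(=O)N1Br
Why: Electrophilic aromatic bromination can only enter C5, the last unsubstituted ring position, which is still activated by three oxygen donors, and it is done here because no alkene is yet present to compete for the halogen.

Step 4
Reactants: 4 3-bromo-6-hydroxy-5-iodo-2-methoxy-4-(methoxymethoxy)benzaldehyde
Product: 5 4-bromo-2-(hydroxymethyl)-6-iodo-3-methoxy-5-(methoxymethoxy)phenol
Conditions: NaBH4, THF/MeOH, 0 °C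
Reagents that add atoms: none
Why: Borohydride reduction of the aldehyde gives the 2-hydroxybenzyl alcohol and leaves the aryl halides and the acetal untouched.

Step 5
Reactants: 5 4-bromo-2-(hydroxymethyl)-6-iodo-3-methoxy-5-(methoxymethoxy)phenol
Product: 6 4-bromo-6-iodo-3-methoxy-5-(methoxymethoxy)-2-[(4-methylbenzenesulfonyl)methyl]phenol
Conditions: p-TolSO2H (1.2 equiv), CH2Cl2, rt
Reagents that add atoms: 4-methylbenzenesulfinic acid, Cc1ccc(cc1)S(=O)O
Why: Acid-promoted SN1-type benzylic substitution works because the benzylic alcohol, with three ortho/para oxygen donors, ionises readily and the sulfinate is alkylated at sulfur, while the weak sulfinic acid in an aprotic solvent should not cleave the aryl MOM ether.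

Step 6
Reactants: 7 ethyl 5-oxohexanoate
Product: 8 ethyl 5-methylhex-5-enoate
Conditions: Ph3PCH3Br, KOtBu, THF, 0 °C to rt
Reagents that add atoms: methyltriphenylphosphonium bromide, C[P+](c1ccccc1)(c1ccccc1)c1ccccc1.[Br-]
Why: Wittig methylenation with the non-stabilised ylide converts the ketone much faster than the ester.

Step 7
Reactants: 8 ethyl 5-methylhex-5-enoate
Product: 9 5-methylhex-5-enal
Conditions: iBu2AlH (1.05 equiv), CH2Cl2, −78 °C; aqueous work-up
Reagents that add atoms: none
Why: Half-reduction of the ester with iBu2AlH stops at the aldehyde because the tetrahedral aluminium acetal is stable at −78 °C until work-up.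

Step 8
Reactants: 6 4-bromo-6-iodo-3-methoxy-5-(methoxymethoxy)-2-[(4-methylbenzenesulfonyl)methyl]phenol; 9 5-methylhex-5-enal
Product: 12 (3R)-6-bromo-8-iodo-5-methoxy-7-(methoxymethoxy)-3-(3-methylbut-3-en-1-yl)-3,4-dihydro-2H-chromen-2-ol as an anomeric mixture, via ortho-quinone methide 10 (not isolated), via catalyst enamine 11 (not isolated)
Conditions: (S)-2-[diphenyl(trimethylsilyloxy)methyl]pyrrolidine (20 mol %), Na2CO3 (1.5 equiv), 9 (2.5 equiv), CH2Cl2, 0 °C to rt
Reagents that add atoms: none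
Why: Carbonate deprotonates the phenol of 6 and 1,4-elimination of toluenesulfinate gives ortho-quinone methide 10 (O=C2–C1=CH2), while the secondary amine condenses with 9 to the (E)-enamine 11; the enamine α-carbon adds in a conjugate (Michael-type) fashion to the methide CH2, which rearomatises ring A and forms the CH2–C3 bond, and the phenoxide then adds to the iminium carbon before hydrolysis releases the catalyst and the lactol. The closest known reaction is the diarylprolinol silyl ether-catalysed formal [4+2] cycloaddition of aldehydes with ortho-quinone methides generated in situ from 2-(sulfonylmethyl)phenols. The oxygen ring of the chroman-2-ol closes by 6-exo-trig attack of the C2 phenoxide oxygen on the iminium (or aldehyde) carbon. The new C3 centre is set by the catalyst: the diphenyl(silyloxy)methyl group of the (S)-pyrrolidine blocks one face of the s-trans enamine, so the methide is attacked through the Si face of the enamine α-carbon and the (R) configuration should result, while the anomeric carbon is left as a mixture because it later becomes sp2. The step needs the methide to be captured by the enamine faster than it oligomerises or adds sulfinate, which is secured by its slow release from the sulfone with a heterogeneous base, by the excess of aldehyde and by the oxygen donors (OMe, OMOM) that temper its electrophilicity; the α-branched lactol does not re-form an enamine, so the centre should not erode.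

Step 9
Reactants: 12 (3R)-6-bromo-8-iodo-5-methoxy-7-(methoxymethoxy)-3-(3-methylbut-3-en-1-yl)-3,4-dihydro-2H-chromen-2-ol
Product: 14 (3R)-3-{[3-bromo-6-hydroxy-5-iodo-2-methoxy-4-(methoxymethoxy)phenyl]methyl}-6-methylhept-6-en-2-ol (both C2 epimers), via open-chain aldehyde 13 (not isolated)
Conditions: MeMgBr (4 equiv), THF, −20 °C to rt; then H2O
Reagents that add atoms: methylmagnesium bromide, C[Mg]Br
Why: Grignard 1,2-addition works because the magnesium alkoxide of the lactol opens to the phenoxide aldehyde 13, to which MeMgBr adds faster than it enolises, so the adjacent (R) centre is kept and the new carbinol centre, formed as a mixture, is removed in step 11.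

Step 10
Reactants: 14 (3R)-3-{[3-bromo-6-hydroxy-5-iodo-2-methoxy-4-(methoxymethoxy)phenyl]methyl}-6-methylhept-6-en-2-ol
Product: 15 (3R)-3-{[3-bromo-5-iodo-2-methoxy-4,6-bis(methoxymethoxy)phenyl]methyl}-6-methylhept-6-en-2-ol (both C2 epimers)
Conditions: MOMCl (1.3 equiv), K2CO3, acetone, rt
Reagents that add atoms: chloromethyl methyl ether, COCCl
Why: Williamson-type O-alkylation is selective because carbonate ionises only the phenol, not the secondary alcohol.

Step 11
Reactants: 15 (3R)-3-{[3-bromo-5-iodo-2-methoxy-4,6-bis(methoxymethoxy)phenyl]methyl}-6-methylhept-6-en-2-ol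
Product: 16 (3R)-3-{[3-bromo-5-iodo-2-methoxy-4,6-bis(methoxymethoxy)phenyl]methyl}-6-methylhept-6-en-2-one
Conditions: Dess–Martin periodinane (1.5 equiv), CH2Cl2, 0 °C to rt
Reagents that add atoms: none
Why: Dess–Martin oxidation gives the methyl ketone under non-basic conditions, so the α-centre should not epimerise.

Step 12
Reactants: 16 (3R)-3-{[3-bromo-5-iodo-2-methoxy-4,6-bis(methoxymethoxy)phenyl]methyl}-6-methylhept-6-en-2-one
Product: 17 1-bromo-3-iodo-6-methoxy-2,4-bis(methoxymethoxy)-5-[(2R)-5-methyl-2-(prop-1-en-2-yl)hex-5-en-1-yl]benzene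
Conditions: Cp2TiMe2 (3 equiv), toluene, 65 °C, dark
Reagents that add atoms: dimethyltitanocene, C[Ti+2]C.c1cc[cH-]c1.c1cc[cH-]c1
Why: Petasis methylenation through Cp2Ti=CH2 turns the ketone into the isopropenyl group without base, so the neighbouring stereocentre is not enolised, and aryl halides and acetals are inert to the reagent.

Step 13
Reactants: 18 3-hydroxybenzaldehyde
Product: 19 3-(methoxymethoxy)benzaldehyde
Conditions: MOMCl (1.2 equiv), iPr2NEt, CH2Cl2, 0 °C to rt
Reagents that add atoms: chloromethyl methyl ether, COCCl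
Why: Williamson-type O-alkylation protects the ring B phenol with the same acetal group as ring A, so that all three are removed together at the end.

Step 14
Reactants: 17 1-bromo-3-iodo-6-methoxy-2,4-bis(methoxymethoxy)-5-[(2R)-5-methyl-2-(prop-1-en-2-yl)hex-5-en-1-yl]benzene; 19 3-(methoxymethoxy)benzaldehyde
Product: 21 {3-bromo-4-methoxy-2,6-bis(methoxymethoxy)-5-[(2R)-5-methyl-2-(prop-1-en-2-yl)hex-5-en-1-yl]phenyl}[3-(methoxymethoxy)phenyl]methanol (carbinol epimers), via aryllithium 20 (not isolated)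
Conditions: n-BuLi (1.05 equiv), THF, −78 °C; then 19 (1.2 equiv), −78 to −40 °C; then H2O
Reagents that add atoms: none
Why: Iodine–lithium exchange is far faster than bromine–lithium exchange and gives the C3 aryllithium held by its two OMOM neighbours, which undergoes 1,2-addition to the aldehyde; the new carbinol centre, formed as a mixture, is removed in step 15.

Step 15
Reactants: 21 {3-bromo-4-methoxy-2,6-bis(methoxymethoxy)-5-[(2R)-5-methyl-2-(prop-1-en-2-yl)hex-5-en-1-yl]phenyl}[3-(methoxymethoxy)phenyl]methanol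
Product: 22 {3-bromo-4-methoxy-2,6-bis(methoxymethoxy)-5-[(2R)-5-methyl-2-(prop-1-en-2-yl)hex-5-en-1-yl]phenyl}[3-(methoxymethoxy)phenyl]methanone
Conditions: Dess–Martin periodinane (1.5 equiv), CH2Cl2, rt
Reagents that add atoms: none
Why: Dess–Martin oxidation of the hindered diaryl carbinol gives the benzophenone without touching the alkenes or the aryl bromide.

Step 16
Reactants: 23 3-methylbut-1-yne
Product: 24 4,4,5,5-tetramethyl-2-[(1E)-3-methylbut-1-en-1-yl]-1,3,2-dioxaborolane
Conditions: pinacolborane (1.1 equiv), Cp2Zr(H)Cl (5 mol %), CH2Cl2, rt, sealed vessel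
Reagents that add atoms: pinacolborane, CC1(C)OBOC1(C)C
Why: Zirconocene-hydride-catalysed hydroboration of the terminal alkyne adds H and B syn with boron on the terminal carbon, which fixes the (E) geometry.

Step 17
Reactants: 22 {3-bromo-4-methoxy-2,6-bis(methoxymethoxy)-5-[(2R)-5-methyl-2-(prop-1-en-2-yl)hex-5-en-1-yl]phenyl}[3-(methoxymethoxy)phenyl]methanone; 24 4,4,5,5-tetramethyl-2-[(1E)-3-methylbut-1-en-1-yl]-1,3,2-dioxaborolane
Product: 25 {4-methoxy-2,6-bis(methoxymethoxy)-3-[(1E)-3-methylbut-1-en-1-yl]-5-[(2R)-5-methyl-2-(prop-1-en-2-yl)hex-5-en-1-yl]phenyl}[3-(methoxymethoxy)phenyl]methanone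
Conditions: Pd(OAc)2 (5 mol %), SPhos (10 mol %), K3PO4, toluene/H2O, 80 °C
Reagents that add atoms: none
Why: Suzuki–Miyaura coupling with a dialkylbiarylphosphine ligand handles the di-ortho-oxygenated aryl bromide and transfers the alkenyl group with retention of the (E) geometry.

Step 18
Reactants: 25 {4-methoxy-2,6-bis(methoxymethoxy)-3-[(1E)-3-methylbut-1-en-1-yl]-5-[(2R)-5-methyl-2-(prop-1-en-2-yl)hex-5-en-1-yl]phenyl}[3-(methoxymethoxy)phenyl]methanone
Product: 26 {2,6-dihydroxy-4-methoxy-3-[(1E)-3-methylbut-1-en-1-yl]-5-[(2R)-5-methyl-2-(prop-1-en-2-yl)hex-5-en-1-yl]phenyl}(3-hydroxyphenyl)methanone (CNP0208548.1)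
Conditions: TMSOTf, 2,2′-bipyridyl, CH3CN, 0 °C to rt; then H2O
Reagents that add atoms: none
Why: Silyl-triflate-mediated acetal cleavage, buffered by bipyridyl, converts the aryl MOM ethers into aryl silyl ethers that hydrolyse on aqueous work-up, so no strong protic acid meets the C2 phenol and the isopropenyl group together.

**Compound list**

1 | 2,4-dihydroxy-6-methoxybenzaldehyde | O=Cc1c(O)cc(O)cc1OC | starting material
2 | 2-hydroxy-6-methoxy-4-(methoxymethoxy)benzaldehyde | O=Cc1c(O)cc(OCOC)cc1OC | intermediate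
3 | 2-hydroxy-3-iodo-6-methoxy-4-(methoxymethoxy)benzaldehyde | O=Cc1c(O)c(I)c(OCOC)cc1OC | intermediate
4 | 3-bromo-6-hydroxy-5-iodo-2-methoxy-4-(methoxymethoxy)benzaldehyde | O=Cc1c(O)c(I)c(OCOC)c(Br)c1OC | intermediate
5 | 4-bromo-2-(hydroxymethyl)-6-iodo-3-methoxy-5-(methoxymethoxy)phenol | OCc1c(O)c(I)c(OCOC)c(Br)c1OC | intermediate
6 | 4-bromo-6-iodo-3-methoxy-5-(methoxymethoxy)-2-[(4-methylbenzenesulfonyl)methyl]phenol | Cc1ccc(cc1)S(=O)(=O)Cc1c(O)c(I)c(OCOC)c(Br)c1OC | intermediate
7 | ethyl 5-oxohexanoate | CCOC(=O)CCCC(C)=O | starting material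
8 | ethyl 5-methylhex-5-enoate | CCOC(=O)CCCC(C)=C | intermediate
9 | 5-methylhex-5-enal | C=C(C)CCCC=O | intermediate
10 | 4-bromo-2-iodo-5-methoxy-3-(methoxymethoxy)-6-methylidenecyclohexa-2,4-dien-1-one | C=C1C(=O)C(I)=C(OCOC)C(Br)=C1OC | intermediate (not isolated)
11 | (2S)-2-[diphenyl(trimethylsilyloxy)methyl]-1-[(1E)-5-methylhexa-1,5-dien-1-yl]pyrrolidine | C=C(C)CC/C=C/N1CCC[C@H]1C(O[Si](C)(C)C)(c1ccccc1)c1ccccc1 | intermediate (not isolated)
12 | (3R)-6-bromo-8-iodo-5-methoxy-7-(methoxymethoxy)-3-(3-methylbut-3-en-1-yl)-3,4-dihydro-2H-chromen-2-ol (anomeric mixture) | C=C(C)CC[C@@H]1Cc2c(OC)c(Br)c(OCOC)c(I)c2OC1O | intermediate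
13 | (2R)-2-{[3-bromo-6-hydroxy-5-iodo-2-methoxy-4-(methoxymethoxy)phenyl]methyl}-5-methylhex-5-enal | C=C(C)CC[C@@H](C=O)Cc1c(O)c(I)c(OCOC)c(Br)c1OC | intermediate (not isolated)
14 | (3R)-3-{[3-bromo-6-hydroxy-5-iodo-2-methoxy-4-(methoxymethoxy)phenyl]methyl}-6-methylhept-6-en-2-ol (C2 epimers) | C=C(C)CC[C@@H](C(C)O)Cc1c(O)c(I)c(OCOC)c(Br)c1OC | intermediate
15 | (3R)-3-{[3-bromo-5-iodo-2-methoxy-4,6-bis(methoxymethoxy)phenyl]methyl}-6-methylhept-6-en-2-ol (C2 epimers) | C=C(C)CC[C@@H](C(C)O)Cc1c(OCOC)c(I)c(OCOC)c(Br)c1OC | intermediate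
16 | (3R)-3-{[3-bromo-5-iodo-2-methoxy-4,6-bis(methoxymethoxy)phenyl]methyl}-6-methylhept-6-en-2-one | C=C(C)CC[C@@H](C(C)=O)Cc1c(OCOC)c(I)c(OCOC)c(Br)c1OC | intermediate
17 | 1-bromo-3-iodo-6-methoxy-2,4-bis(methoxymethoxy)-5-[(2R)-5-methyl-2-(prop-1-en-2-yl)hex-5-en-1-yl]benzene | C=C(C)CC[C@H](Cc1c(OCOC)c(I)c(OCOC)c(Br)c1OC)C(=C)C | intermediate
18 | 3-hydroxybenzaldehyde | O=Cc1cccc(O)c1 | starting material
19 | 3-(methoxymethoxy)benzaldehyde | O=Cc1cccc(OCOC)c1 | intermediate
20 | {3-bromo-4-methoxy-2,6-bis(methoxymethoxy)-5-[(2R)-5-methyl-2-(prop-1-en-2-yl)hex-5-en-1-yl]phenyl}lithium | C=C(C)CC[C@H](Cc1c(OCOC)c([Li])c(OCOC)c(Br)c1OC)C(=C)C | intermediate (not isolated)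
21 | {3-bromo-4-methoxy-2,6-bis(methoxymethoxy)-5-[(2R)-5-methyl-2-(prop-1-en-2-yl)hex-5-en-1-yl]phenyl}[3-(methoxymethoxy)phenyl]methanol (carbinol epimers) | C=C(C)CC[C@H](Cc1c(OCOC)c(C(O)c2cccc(OCOC)c2)c(OCOC)c(Br)c1OC)C(=C)C | intermediate
22 | {3-bromo-4-methoxy-2,6-bis(methoxymethoxy)-5-[(2R)-5-methyl-2-(prop-1-en-2-yl)hex-5-en-1-yl]phenyl}[3-(methoxymethoxy)phenyl]methanone | C=C(C)CC[C@H](Cc1c(OCOC)c(C(=O)c2cccc(OCOC)c2)c(OCOC)c(Br)c1OC)C(=C)C | intermediate
23 | 3-methylbut-1-yne | CC(C)C#C | starting material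
24 | 4,4,5,5-tetramethyl-2-[(1E)-3-methylbut-1-en-1-yl]-1,3,2-dioxaborolane | CC(C)/C=C/B1OC(C)(C)C(C)(C)O1 | intermediate
25 | {4-methoxy-2,6-bis(methoxymethoxy)-3-[(1E)-3-methylbut-1-en-1-yl]-5-[(2R)-5-methyl-2-(prop-1-en-2-yl)hex-5-en-1-yl]phenyl}[3-(methoxymethoxy)phenyl]methanone | C=C(C)CC[C@H](Cc1c(OCOC)c(C(=O)c2cccc(OCOC)c2)c(OCOC)c(/C=C/C(C)C)c1OC)C(=C)C | intermediate
26 | {2,6-dihydroxy-4-methoxy-3-[(1E)-3-methylbut-1-en-1-yl]-5-[(2R)-5-methyl-2-(prop-1-en-2-yl)hex-5-en-1-yl]phenyl}(3-hydroxyphenyl)methanone | C=C(C)CC[C@H](Cc1c(O)c(C(=O)c2cccc(O)c2)c(O)c(/C=C/C(C)C)c1OC)C(=C)C | target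

**Step count and risks**

Total step count: 18. Longest linear sequence: 14 steps (steps 1–5, 8–12, 14, 15, 17, 18).

Steps most likely to fail:

Step 8. The unsubstituted methide may oligomerise or dimerise by hetero-Diels–Alder reaction before the enamine captures it, or enantiomeric purity may erode through the open-chain aldehyde. The fallback is an auxiliary-controlled enolate alkylation that sets out from 5 and 8 and returns at 15. The phenol of 5 is protected (MOMCl, K2CO3, acetone) to give the phenol-protected benzylic alcohol F1, which PPh3/CBr4 converts into benzylic bromide F2. Ester 8 is saponified (LiOH, THF/H2O) to 5-methylhex-5-enoic acid F3, which is joined to (S)-4-benzyl-1,3-oxazolidin-2-one by the pivaloyl mixed-anhydride method (PivCl, Et3N, LiCl) to give N-acyl oxazolidinone F4. Deprotonation of F4 with NaN(SiMe3)2 (THF, −78 °C) and alkylation by F2 on the enolate face away from the benzyl group should give alkylated imide F5 with the (R) centre. LiBH4 (Et2O, 0 °C) then releases the auxiliary and gives primary alcohol F6, Dess–Martin oxidation gives aldehyde F7, and MeMgBr (THF, −78 °C) converts F7 into 15, from which step 11 follows.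

Step 18. When the C2 phenol is set free next to the isopropenyl group, traces of acid may close a 2,2-dimethylchroman ring, and the two hindered ring A acetals may cleave incompletely. The fallback keeps the C2 oxygen as an allyl ether until the acetals are gone and removes it last under neutral palladium catalysis; it sets out from 14 and returns at 26. Compound 14 is O-allylated at the phenol (allyl bromide, K2CO3, acetone) to give allyl ether alcohol F8. Dess–Martin oxidation gives methyl ketone F9 and Cp2TiMe2 gives isopropenyl aryl iodide F10. Iodine–lithium exchange (n-BuLi, −78 °C) and addition to 19 give carbinol F11, which Dess–Martin periodinane oxidises to bromo benzophenone F12. Suzuki–Miyaura coupling with 24 (Pd(OAc)2, SPhos, K3PO4) gives alkenyl benzophenone F13. TMSOTf/2,2′-bipyridyl followed by water removes the two MOM groups while the C2 oxygen stays allylated, giving allyl ether diphenol F14. Pd(PPh3)4 (catalytic) with morpholine in THF at rt then transfers the allyl group to the amine and gives 26.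

Step 2. The iodination may show poor site selectivity between C3 and C5, or iodine may migrate during the bromination that follows. The fallback fixes the site by directed ortho-metalation instead of electrophilic substitution; it sets out from 2 and returns at 3. The remaining phenol of 2 is protected (MOMCl, NaH, DMF) to give 2-methoxy-4,6-bis(methoxymethoxy)benzaldehyde F15. After masking of the formyl group in the flask by addition of LiN(Me)CH2CH2NMe2, n-BuLi removes the only ring hydrogen flanked by two OMOM groups, and I2 followed by aqueous work-up gives 3-iodo-6-methoxy-2,4-bis(methoxymethoxy)benzaldehyde F16. The acetal ortho to the formyl group, activated by the neighbouring carbonyl, is then cleaved selectively (catalytic HCl, MeOH, 0 °C), which gives 3.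

**Further compounds**

F1 | step 8 | [3-bromo-5-iodo-2-methoxy-4,6-bis(methoxymethoxy)phenyl]methanol | OCc1c(OCOC)c(I)c(OCOC)c(Br)c1OC
F2 | step 8 | 1-bromo-5-(bromomethyl)-3-iodo-6-methoxy-2,4-bis(methoxymethoxy)benzene | BrCc1c(OCOC)c(I)c(OCOC)c(Br)c1OC
F3 | step 8 | 5-methylhex-5-enoic acid | C=C(C)CCCC(=O)O
F4 | step 8 | (4S)-4-benzyl-3-(5-methylhex-5-enoyl)-1,3-oxazolidin-2-one | C=C(C)CCCC(=O)N1[C@@H](Cc2ccccc2)COC1=O
F5 | step 8 | (4S)-4-benzyl-3-[(2R)-2-{[3-bromo-5-iodo-2-methoxy-4,6-bis(methoxymethoxy)phenyl]methyl}-5-methylhex-5-enoyl]-1,3-oxazolidin-2-one | C=C(C)CC[C@@H](C(=O)N1[C@@H](Cc2ccccc2)COC1=O)Cc1c(OCOC)c(I)c(OCOC)c(Br)c1OC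
F6 | step 8 | (2R)-2-{[3-bromo-5-iodo-2-methoxy-4,6-bis(methoxymethoxy)phenyl]methyl}-5-methylhex-5-en-1-ol | C=C(C)CC[C@@H](CO)Cc1c(OCOC)c(I)c(OCOC)c(Br)c1OC
F7 | step 8 | (2R)-2-{[3-bromo-5-iodo-2-methoxy-4,6-bis(methoxymethoxy)phenyl]methyl}-5-methylhex-5-enal | C=C(C)CC[C@@H](C=O)Cc1c(OCOC)c(I)c(OCOC)c(Br)c1OC
F8 | step 18 | (3R)-3-{[3-bromo-5-iodo-2-methoxy-4-(methoxymethoxy)-6-(prop-2-en-1-yloxy)phenyl]methyl}-6-methylhept-6-en-2-ol | C=C(C)CC[C@@H](C(C)O)Cc1c(OCC=C)c(I)c(OCOC)c(Br)c1OC
F9 | step 18 | (3R)-3-{[3-bromo-5-iodo-2-methoxy-4-(methoxymethoxy)-6-(prop-2-en-1-yloxy)phenyl]methyl}-6-methylhept-6-en-2-one | C=C(C)CC[C@@H](C(C)=O)Cc1c(OCC=C)c(I)c(OCOC)c(Br)c1OC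
F10 | step 18 | 1-bromo-3-iodo-6-methoxy-2-(methoxymethoxy)-5-[(2R)-5-methyl-2-(prop-1-en-2-yl)hex-5-en-1-yl]-4-(prop-2-en-1-yloxy)benzene | C=C(C)CC[C@H](Cc1c(OCC=C)c(I)c(OCOC)c(Br)c1OC)C(=C)C
F11 | step 18 | {3-bromo-4-methoxy-2-(methoxymethoxy)-5-[(2R)-5-methyl-2-(prop-1-en-2-yl)hex-5-en-1-yl]-6-(prop-2-en-1-yloxy)phenyl}[3-(methoxymethoxy)phenyl]methanol | C=C(C)CC[C@H](Cc1c(OCC=C)c(C(O)c2cccc(OCOC)c2)c(OCOC)c(Br)c1OC)C(=C)C
F12 | step 18 | {3-bromo-4-methoxy-2-(methoxymethoxy)-5-[(2R)-5-methyl-2-(prop-1-en-2-yl)hex-5-en-1-yl]-6-(prop-2-en-1-yloxy)phenyl}[3-(methoxymethoxy)phenyl]methanone | C=C(C)CC[C@H](Cc1c(OCC=C)c(C(=O)c2cccc(OCOC)c2)c(OCOC)c(Br)c1OC)C(=C)C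
F13 | step 18 | {4-methoxy-2-(methoxymethoxy)-3-[(1E)-3-methylbut-1-en-1-yl]-5-[(2R)-5-methyl-2-(prop-1-en-2-yl)hex-5-en-1-yl]-6-(prop-2-en-1-yloxy)phenyl}[3-(methoxymethoxy)phenyl]methanone | C=C(C)CC[C@H](Cc1c(OCC=C)c(C(=O)c2cccc(OCOC)c2)c(OCOC)c(/C=C/C(C)C)c1OC)C(=C)C
F14 | step 18 | {2-hydroxy-4-methoxy-3-[(1E)-3-methylbut-1-en-1-yl]-5-[(2R)-5-methyl-2-(prop-1-en-2-yl)hex-5-en-1-yl]-6-(prop-2-en-1-yloxy)phenyl}(3-hydroxyphenyl)methanone | C=C(C)CC[C@H](Cc1c(OCC=C)c(C(=O)c2cccc(O)c2)c(O)c(/C=C/C(C)C)c1OC)C(=C)C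
F15 | step 2 | 2-methoxy-4,6-bis(methoxymethoxy)benzaldehyde | O=Cc1c(OCOC)cc(OCOC)cc1OC
F16 | step 2 | 3-iodo-6-methoxy-2,4-bis(methoxymethoxy)benzaldehyde | O=Cc1c(OCOC)c(I)c(OCOC)cc1OC
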